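**Retrosynthetic overview**
1. Feature: the only ring is the 14-membered lactone (C1–C13 plus the ring oxygen). Its C9 ketone and C11 carbinol form a β-hydroxy ketone (aldol) pair, and C11 is separated from the ring oxygen only by C12 and C13, so a small C11–C13 aldehyde can be carried on C1 as its ester.
2. The ring is closed in step 16 at C10–C11 by a SmI2-mediated intramolecular Reformatsky-type aldol of bromo ketone aldehyde 25. Before that, the O13–C1 ester bond (Yamaguchi) joins keto acid 18 (C1–C10) to alcohol 20 (C11–C13, vinyl group as latent C11 aldehyde, from acetaldehyde by crotylboration).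
3. Acid 18: C4–C5 by titanium aldol of β-keto imide 11 (C1–C4) with aldehyde 6 (C5–C9), then 3,5-syn reduction and ethylation of a C9 Weinreb amide.
4. Aldehyde 6: from meso anhydride 1 by catalytic desymmetrisation (sets C6 and C8) via lactone 4.

Key step: step 16

Remark: the route is written for the cinchona catalyst that gives half-ester 2; reducing the ester end of the enantiomer of 2 with LiBH4 leads to the same lactone 4.
Remark: chain intermediates are named with the macrolide numbering (C1 = lactone carbonyl, C13 = carbinol carbon of the ring oxygen).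
Remark: metal or boron alkoxide forms of a step's own product that are cleaved on work-up are not numbered separately.

**Step 1**
Reactants: 1 cis-2,4-dimethylglutaric anhydride (meso)
Product: 2 (2S,4R)-5-methoxy-2,4-dimethyl-5-oxopentanoic acid
Conditions: MeOH, (DHQ)2AQN or (DHQD)2AQN (cat., pseudoenantiomer giving the (2S,4R) product), Et2O, −40 °C
Reagents that add atoms: methanol, CO
Why: Cinchona-alkaloid-catalysed alcoholysis of a meso anhydride should differentiate the two enantiotopic carbonyl groups, which fixes the absolute configuration of both methyl-bearing centres (C6 and C8) in one operation.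

**Step 2**
Reactants: 2 (2S,4R)-5-methoxy-2,4-dimethyl-5-oxopentanoic acid
Product: 4 (3R,5S)-3,5-dimethyloxan-2-one, via hydroxy ester 3 (not isolated)
Conditions: BH3·SMe2, THF, 0 °C → rt; MeOH; then TsOH (cat.), toluene, rt
Reagents that add atoms: none
Why: Borane reduces a carboxylic acid far faster than an ester (chemoselective acid reduction), and the δ-hydroxy ester should close to the six-membered lactone under acid catalysis without touching either stereocentre.

**Step 3**
Reactants: 4 (3R,5S)-3,5-dimethyloxan-2-one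
Product: 5 (2R,4S)-5-hydroxy-N-methoxy-N,2,4-trimethylpentanamide
Conditions: MeONHMe·HCl, AlMe3, CH2Cl2, 0 °C → rt; aq. KNaC4H4O6 work-up
Reagents that add atoms: N,O-dimethylhydroxylamine hydrochloride, CNOC.Cl
Why: Weinreb aminolysis of a lactone by the aluminium amide opens the ring and puts the future C9 carbonyl into a form that later accepts exactly one ethyl group; the crude hydroxy amide is used at once so that it cannot relactonise.

**Step 4**
Reactants: 5 (2R,4S)-5-hydroxy-N-methoxy-N,2,4-trimethylpentanamide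
Product: 6 (2R,4S)-N-methoxy-N,2,4-trimethyl-5-oxopentanamide
Conditions: Dess–Martin periodinane, NaHCO3, CH2Cl2, 0 °C → rt
Reagents that add atoms: none
Why: Dess–Martin oxidation under buffered, non-basic conditions should give the α-methyl aldehyde without epimerising C6; the amide is inert and the aldehyde is used directly.

**Step 5**
Reactants: 7 (R)-4-benzyl-3-propionyl-1,3-oxazolidin-2-one; 8 propanal
Product: 10 (R)-4-benzyl-3-[(2R,3S)-3-hydroxy-2-methylpentanoyl]-1,3-oxazolidin-2-one, via boron enolate 9 (not isolated)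
Conditions: Bu2BOTf, Et3N, CH2Cl2, −78 → 0 °C; 8, −78 → 0 °C; then pH 7 buffer, MeOH, H2O2
Reagents that add atoms: none
Why: Evans syn-aldol reaction: the (Z)-boron enolate reacts through a Zimmerman–Traxler chair on the face away from the benzyl group, which sets the 2R methyl centre (the carbinol centre is removed in step 6).

**Step 6**
Reactants: 10 (R)-4-benzyl-3-[(2R,3S)-3-hydroxy-2-methylpentanoyl]-1,3-oxazolidin-2-one
Product: 11 (R)-4-benzyl-3-[(R)-2-methyl-3-oxopentanoyl]-1,3-oxazolidin-2-one
Conditions: SO3·pyridine, DMSO, iPr2NEt, CH2Cl2, −10 °C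
Reagents that add atoms: none
Why: Parikh–Doering oxidation gives the β-keto imide, whose C2 centre should not epimerise because A(1,3) strain keeps its C–H bond out of alignment with both carbonyl π systems.

**Step 7**
Reactants: 11 (R)-4-benzyl-3-[(R)-2-methyl-3-oxopentanoyl]-1,3-oxazolidin-2-one; 6 (2R,4S)-N-methoxy-N,2,4-trimethyl-5-oxopentanamide
Product: 13 C1–C9 keto aldol adduct (2R,4R,5S,6S,8R), via titanium enolate 12 (not isolated)
Conditions: TiCl4, iPr2NEt, CH2Cl2, −5 °C; then 6, −78 → −40 °C; aq. NH4Cl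
Reagents that add atoms: none
Why: Titanium aldol of a β-keto imide: the (Z)-chlorotitanium enolate at C4 adds through a closed chair in which the C2 methyl centre directs the enolate face, giving the 2,4-syn-4,5-syn adduct (C4 R, C5 S), and the anti-Felkin preference of a Z-enolate towards the α-methyl aldehyde matches the required 5,6-anti relation.

**Step 8**
Reactants: 13 C1–C9 keto aldol adduct
Product: 14 C1–C9 3,5-syn diol (2R,3S,4R,5S,6S,8R)
Conditions: Zn(BH4)2, CH2Cl2/Et2O, −78 → −20 °C
Reagents that add atoms: none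
Why: Chelation-controlled reduction: zinc ties the C5 hydroxyl and the C3 ketone into a six-membered chelate and hydride should be delivered to give the 3,5-syn diol (C3 S), while imide and Weinreb amide are not reduced at this temperature.

**Step 9**
Reactants: 14 C1–C9 3,5-syn diol
Product: 15 C1–C9 3,5-bis-O-TBS imide
Conditions: TBSOTf, 2,6-lutidine, CH2Cl2, −78 → 0 °C
Reagents that add atoms: tert-butyldimethylsilyl trifluoromethanesulfonate, CC(C)(C)[Si](C)(C)OS(=O)(=O)C(F)(F)F
Why: Silyl triflate with a hindered pyridine base silylates both hindered secondary hydroxyls; it is done promptly so that the C5 hydroxyl cannot lactonise onto the imide or the amide.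

**Step 10**
Reactants: 15 C1–C9 3,5-bis-O-TBS imide
Product: 17 (2R,3S,4R,5S,6S,8R)-3,5-bis[(tert-butyldimethylsilyl)oxy]-9-[methoxy(methyl)amino]-2,4,6,8-tetramethyl-9-oxononanoic acid, via peroxy acid 16 (not isolated)
Conditions: LiOH, H2O2, THF/H2O, 0 °C; then aq. Na2SO3
Reagents that add atoms: hydrogen peroxide (as LiOOH), OO
Why: Hydroperoxide cleavage of an N-acyl oxazolidinone: LiOOH attacks the exocyclic carbonyl selectively and sulfite reduces the peracid, so the Weinreb amide, the silyl ethers and the C2 configuration should be unaffected.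

**Step 11**
Reactants: 17 C1–C9 acid Weinreb amide
Product: 18 (2R,3S,4R,5S,6S,8R)-3,5-bis[(tert-butyldimethylsilyl)oxy]-2,4,6,8-tetramethyl-9-oxoundecanoic acid
Conditions: EtMgBr (excess), THF, 0 °C; cold 1 M HCl work-up
Reagents that add atoms: ethylmagnesium bromide, CC[Mg]Br
Why: Weinreb ketone synthesis: the first equivalent forms the unreactive magnesium carboxylate, further reagent adds once to the N-methoxy-N-methylamide to give a chelated tetrahedral adduct that releases the ethyl ketone only on work-up, so neither over-addition nor epimerisation at C8 is expected.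

**Step 12**
Reactants: 19 acetaldehyde
Product: 20 (2R,3R)-3-methylpent-4-en-2-ol
Conditions: cis-2-butene, n-BuLi, KOtBu, THF, −78 → −45 °C; (−)-Ipc2BOMe, −78 °C; BF3·OEt2; then 19, −78 °C; NaOH, H2O2
Reagents that add atoms: cis-2-butene (delivered as its (Z)-crotyldiisopinocampheylborane), C/C=C\C
Why: Brown asymmetric crotylboration: the (Z)-crotylborane adds through a closed six-membered chair, so Z geometry gives the 12,13-syn relation and the isopinocampheyl groups derived from (+)-α-pinene select the si face of the aldehyde (C13 R, C12 R in 20).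

**Step 13**
Reactants: 18 C1–C10 keto acid; 20 (2R,3R)-3-methylpent-4-en-2-ol
Product: 22 (2R,3R)-3-methylpent-4-en-2-yl ester of 18, via mixed anhydride 21 (not isolated)
Conditions: 2,4,6-Cl3C6H2COCl, Et3N, THF, rt; then 20, DMAP, toluene, rt
Reagents that add atoms: none
Why: Yamaguchi esterification: DMAP attacks the mixed anhydride at the aliphatic carbonyl and the acylpyridinium acylates the secondary alcohol with retention at C13 and, as usual for this method, without epimerisation at C2.

**Step 14**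
Reactants: 22 (2R,3R)-3-methylpent-4-en-2-yl ester of 18
Product: 24 C10-bromo derivative of 22 (epimers at C10), via enol silane 23 (not isolated)
Conditions: LiN(SiMe3)2, Me3SiCl, Et3N, THF, −78 °C; then NBS, THF, −78 → 0 °C
Reagents that add atoms: N-bromosuccinimide, O=C1CCC(=O)N1Br
Why: Kinetic deprotonation removes a proton from the unhindered C10 methylene in preference to the C8 methine and to the less acidic, congested C2 ester position; the enol silane is far more nucleophilic towards NBS than the terminal alkene, so bromine should enter at C10 only, and both C10 epimers later give the same enolate.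

**Step 15**
Reactants: 24 C10-bromo derivative of 22
Product: 25 (2R,3S)-3-methyl-4-oxobutan-2-yl (2R,3S,4R,5S,6S,8R)-10-bromo-3,5-bis[(tert-butyldimethylsilyl)oxy]-2,4,6,8-tetramethyl-9-oxoundecanoate (epimers at C10)
Conditions: O3, pyridine, CH2Cl2, −78 °C; cold aqueous wash; used at once
Reagents that add atoms: ozone, [O-][O+]=O
Why: Ozonolysis in the presence of pyridine, which decomposes the carbonyl oxide directly to the aldehyde, so no phosphine or sulfide (both of which attack α-bromo ketones) is needed; C12 is not touched and the elimination-prone β-acyloxy aldehyde is carried straight into step 16.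

**Step 16**
Reactants: 25 bromo ketone aldehyde (epimers at C10)
Product: 27 3,5-bis-O-(tert-butyldimethylsilyl)-8,8a-deoxyoleandolide, via samarium enolate 26 (not isolated)
Conditions: SmI2 (2.5 equiv), THF, −78 °C, slow addition of 25 (high dilution); aq. NH4Cl at −78 °C
Reagents that add atoms: none
Why: Two single-electron transfers from SmI2 cleave the C10–Br bond, much faster than ketyl formation at the aldehyde or any reduction of the esters, and give a trivalent samarium enolate at C9–C10 only, whichever C10 epimer of the bromide is used. The closest known reaction type is the SmI2-mediated intramolecular Reformatsky/aldol reaction of α-halo carbonyl compounds with tethered aldehydes, which is established for medium and large rings. The enolate carbon C10 adds to the C11 aldehyde in a 14-(enolendo)-exo-trig closure of the macrolactone ring, with samarium bridging the enolate and aldehyde oxygens in a six-membered Zimmerman–Traxler chair that holds the two chain ends together. C10 (R) and the 10,11-syn relation should follow from the (Z)-enolate, which is favoured because it avoids A(1,3) strain between the branched C8 substituent and the C10 methyl, reacting through that chair. C11 (S, 11,12-anti) is controlled by the C12 methyl centre through the anti-Felkin attack typical of Z-enolates, the sense also expected from 1,3-anti induction by the C13 acyloxy group. The step needs enolate formation at C10 alone and cyclisation faster than protonation or dimerisation: the position of the bromine, the absence of any base (no enolisation towards C8 or C2, no elimination of the β-acyloxy aldehyde) and slow addition to excess SmI2 at low temperature are meant to secure this.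

**Step 17**
Reactants: 27 3,5-bis-O-(tert-butyldimethylsilyl)-8,8a-deoxyoleandolide
Product: 28 8,8a-deoxyoleandolide
Conditions: HF·pyridine, pyridine, THF, 0 °C → rt
Reagents that add atoms: none
Why: Fluoride-mediated desilylation under buffered, mildly acidic conditions should remove both silyl ethers without retro-aldol cleavage, dehydration of the β-hydroxy ketone or acyl migration, and no stereocentre is involved.

**Compound list**
1 | cis-2,4-dimethylglutaric anhydride (meso) | C[C@@H]1C[C@H](C)C(=O)OC1=O | starting material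
2 | (2S,4R)-5-methoxy-2,4-dimethyl-5-oxopentanoic acid | OC(=O)[C@@H](C)C[C@@H](C)C(=O)OC | intermediate
3 | methyl (2R,4S)-5-hydroxy-2,4-dimethylpentanoate | OC[C@@H](C)C[C@@H](C)C(=O)OC | intermediate (not isolated)
4 | (3R,5S)-3,5-dimethyloxan-2-one | O=C1OC[C@@H](C)C[C@H]1C | intermediate
5 | (2R,4S)-5-hydroxy-N-methoxy-N,2,4-trimethylpentanamide | OC[C@@H](C)C[C@@H](C)C(=O)N(C)OC | intermediate
6 | (2R,4S)-N-methoxy-N,2,4-trimethyl-5-oxopentanamide | O=C[C@@H](C)C[C@@H](C)C(=O)N(C)OC | intermediate
7 | (R)-4-benzyl-3-propionyl-1,3-oxazolidin-2-one | CCC(=O)N1[C@H](Cc2ccccc2)COC1=O | starting material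
8 | propanal | CCC=O | starting material
9 | (Z)-dibutylboron enolate of 7 | C/C=C(\OB(CCCC)CCCC)N1[C@H](Cc2ccccc2)COC1=O | intermediate (not isolated)
10 | (R)-4-benzyl-3-[(2R,3S)-3-hydroxy-2-methylpentanoyl]-1,3-oxazolidin-2-one | CC[C@H](O)[C@@H](C)C(=O)N1[C@H](Cc2ccccc2)COC1=O | intermediate
11 | (R)-4-benzyl-3-[(R)-2-methyl-3-oxopentanoyl]-1,3-oxazolidin-2-one | CCC(=O)[C@@H](C)C(=O)N1[C@H](Cc2ccccc2)COC1=O | intermediate
12 | (Z)-trichlorotitanium enolate of 11 (enolised at C4) | C/C=C(\O[Ti](Cl)(Cl)Cl)[C@@H](C)C(=O)N1[C@H](Cc2ccccc2)COC1=O | intermediate (not isolated)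
13 | (R)-4-benzyl-3-[(2R,4R,5S,6S,8R)-5-hydroxy-9-[methoxy(methyl)amino]-2,4,6,8-tetramethyl-3,9-dioxononanoyl]-1,3-oxazolidin-2-one | O=C(N1[C@H](Cc2ccccc2)COC1=O)[C@H](C)C(=O)[C@H](C)[C@@H](O)[C@@H](C)C[C@@H](C)C(=O)N(C)OC | intermediate
14 | (R)-4-benzyl-3-[(2R,3S,4R,5S,6S,8R)-3,5-dihydroxy-9-[methoxy(methyl)amino]-2,4,6,8-tetramethyl-9-oxononanoyl]-1,3-oxazolidin-2-one | O=C(N1[C@H](Cc2ccccc2)COC1=O)[C@H](C)[C@@H](O)[C@H](C)[C@@H](O)[C@@H](C)C[C@@H](C)C(=O)N(C)OC | intermediate
15 | 3,5-bis-O-TBS ether of 14 | O=C(N1[C@H](Cc2ccccc2)COC1=O)[C@H](C)[C@@H](O[Si](C)(C)C(C)(C)C)[C@H](C)[C@@H](O[Si](C)(C)C(C)(C)C)[C@@H](C)C[C@@H](C)C(=O)N(C)OC | intermediate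
16 | peroxy acid corresponding to 17 | OOC(=O)[C@H](C)[C@@H](O[Si](C)(C)C(C)(C)C)[C@H](C)[C@@H](O[Si](C)(C)C(C)(C)C)[C@@H](C)C[C@@H](C)C(=O)N(C)OC | intermediate (not isolated)
17 | (2R,3S,4R,5S,6S,8R)-3,5-bis[(tert-butyldimethylsilyl)oxy]-9-[methoxy(methyl)amino]-2,4,6,8-tetramethyl-9-oxononanoic acid | OC(=O)[C@H](C)[C@@H](O[Si](C)(C)C(C)(C)C)[C@H](C)[C@@H](O[Si](C)(C)C(C)(C)C)[C@@H](C)C[C@@H](C)C(=O)N(C)OC | intermediate
18 | (2R,3S,4R,5S,6S,8R)-3,5-bis[(tert-butyldimethylsilyl)oxy]-2,4,6,8-tetramethyl-9-oxoundecanoic acid | OC(=O)[C@H](C)[C@@H](O[Si](C)(C)C(C)(C)C)[C@H](C)[C@@H](O[Si](C)(C)C(C)(C)C)[C@@H](C)C[C@@H](C)C(=O)CC | intermediate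
19 | acetaldehyde | CC=O | starting material
20 | (2R,3R)-3-methylpent-4-en-2-ol | C=C[C@@H](C)[C@@H](C)O | intermediate
21 | mixed anhydride of 18 with 2,4,6-trichlorobenzoic acid | O=C(OC(=O)c1c(Cl)cc(Cl)cc1Cl)[C@H](C)[C@@H](O[Si](C)(C)C(C)(C)C)[C@H](C)[C@@H](O[Si](C)(C)C(C)(C)C)[C@@H](C)C[C@@H](C)C(=O)CC | intermediate (not isolated)
22 | (2R,3R)-3-methylpent-4-en-2-yl (2R,3S,4R,5S,6S,8R)-3,5-bis[(tert-butyldimethylsilyl)oxy]-2,4,6,8-tetramethyl-9-oxoundecanoate | C=C[C@@H](C)[C@@H](C)OC(=O)[C@H](C)[C@@H](O[Si](C)(C)C(C)(C)C)[C@H](C)[C@@H](O[Si](C)(C)C(C)(C)C)[C@@H](C)C[C@@H](C)C(=O)CC | intermediate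
23 | C9–C10 trimethylsilyl enol ether of 22 (Z drawn; geometry without consequence) | C=C[C@@H](C)[C@@H](C)OC(=O)[C@H](C)[C@@H](O[Si](C)(C)C(C)(C)C)[C@H](C)[C@@H](O[Si](C)(C)C(C)(C)C)[C@@H](C)C[C@@H](C)/C(O[Si](C)(C)C)=C/C | intermediate (not isolated)
24 | C10-bromo derivative of 22 (epimers at C10) | C=C[C@@H](C)[C@@H](C)OC(=O)[C@H](C)[C@@H](O[Si](C)(C)C(C)(C)C)[C@H](C)[C@@H](O[Si](C)(C)C(C)(C)C)[C@@H](C)C[C@@H](C)C(=O)C(Br)C | intermediate
25 | (2R,3S)-3-methyl-4-oxobutan-2-yl (2R,3S,4R,5S,6S,8R)-10-bromo-3,5-bis[(tert-butyldimethylsilyl)oxy]-2,4,6,8-tetramethyl-9-oxoundecanoate (epimers at C10) | O=C[C@@H](C)[C@@H](C)OC(=O)[C@H](C)[C@@H](O[Si](C)(C)C(C)(C)C)[C@H](C)[C@@H](O[Si](C)(C)C(C)(C)C)[C@@H](C)C[C@@H](C)C(=O)C(Br)C | intermediate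
26 | (Z)-diiodosamarium C9–C10 enolate of 25 | O=C[C@@H](C)[C@@H](C)OC(=O)[C@H](C)[C@@H](O[Si](C)(C)C(C)(C)C)[C@H](C)[C@@H](O[Si](C)(C)C(C)(C)C)[C@@H](C)C[C@@H](C)/C(O[Sm](I)I)=C/C | intermediate (not isolated)
27 | 3,5-bis-O-(tert-butyldimethylsilyl)-8,8a-deoxyoleandolide | O=C1[C@H](C)[C@@H](O[Si](C)(C)C(C)(C)C)[C@H](C)[C@@H](O[Si](C)(C)C(C)(C)C)[C@@H](C)C[C@@H](C)C(=O)[C@H](C)[C@@H](O)[C@@H](C)[C@@H](C)O1 | intermediate
28 | 8,8a-deoxyoleandolide | C[C@@H]1[C@@H](O)[C@@H](C)C[C@@H](C)C(=O)[C@H](C)[C@@H](O)[C@@H](C)[C@@H](C)OC(=O)[C@H](C)[C@H]1O | target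

**Step count**
Total: 17 steps. Longest linear sequence: 14 steps (steps 1–4, 7–11, 13–17).

**Steps most likely to fail**

Step 16 (key ring closure). The samarium enolate may be protonated or may react with a second molecule before it reaches the tethered aldehyde, or it may add to the wrong aldehyde face, so that the ring forms inefficiently or as C10/C11 diastereomers. Fallback (sets out from 18 and 20, returns to the route at 28): the C10–C11 bond would be made between separate pieces under reagent control and the ring closed at the ester instead. Acid 18 is benzylated (BnBr, Cs2CO3, DMF) to benzyl (2R,3S,4R,5S,6S,8R)-3,5-bis[(tert-butyldimethylsilyl)oxy]-2,4,6,8-tetramethyl-9-oxoundecanoate F1. Alcohol 20 is benzylated (NaH, BnBr, THF) to (3R,4R)-4-(benzyloxy)-3-methylpent-1-ene F2 and ozonised (O3, CH2Cl2, −78 °C; PPh3) to (2S,3R)-3-(benzyloxy)-2-methylbutanal F3. A syn-selective boron aldol of F1 with F3 (Ipc2BOTf, iPr2NEt, CH2Cl2, −78 °C; the enantiomer of the reagent chosen to deliver the 10R,11S adduct) should give the 13-O-benzyl benzyl ester aldol adduct F4. Silylation (TBSOTf, 2,6-lutidine) gives its 11-O-TBS ether F5. Hydrogenolysis (H2, Pd/C, EtOAc) frees the C1 acid and the C13 hydroxyl to give the 3,5,11-tris-O-TBS seco acid F6. Yamaguchi macrolactonisation under high dilution gives 3,5,11-tris-O-TBS-8,8a-deoxyoleandolide F7, and HF·pyridine then gives 28.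

Step 15 (alkene cleavage next to the bromo ketone). While the alkene is cleaved, the α-bromo ketone may undergo substitution or debromination, or the new β-acyloxy aldehyde may lose the carboxylate by elimination. Fallback (sets out from 22, returns at 25): the alkene would be cleaved before bromine is introduced and C11 held as an acetal. Ozonolysis of 22 (O3, CH2Cl2/MeOH, −78 °C; Me2S) gives the (2R,3S)-3-methyl-4-oxobutan-2-yl ester of 18 (keto aldehyde) F8. It is converted without isolation (HC(OMe)3, PPTS, MeOH) into its dimethyl acetal F9. Bromination as in step 14 gives the C10-bromo dimethyl acetal F10, and mild acid hydrolysis (LiBF4, wet MeCN) then releases 25 under non-basic conditions just before step 16.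

Step 14 (bromination at C10). Deprotonation may not be fully regio- and chemoselective (enolisation towards C8 with loss of configuration, or at C2 of the ester), and the enol silane may be brominated twice. Fallback (sets out from 22, returns at 24): regiocontrol would be moved from kinetic deprotonation by a lithium amide to Lewis-acid-directed soft enolisation. Bu2BOTf/iPr2NEt (CH2Cl2, −78 °C), a reagent pair that enolises ethyl ketones on the ethyl side and does not enolise simple esters, converts 22 into the (Z)-dibutylboron enolate of 22 F11, which is brominated in the same flask with NBS to give 24.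

**Further compounds**
F1 | step 16 | benzyl (2R,3S,4R,5S,6S,8R)-3,5-bis[(tert-butyldimethylsilyl)oxy]-2,4,6,8-tetramethyl-9-oxoundecanoate | O=C(OCc1ccccc1)[C@H](C)[C@@H](O[Si](C)(C)C(C)(C)C)[C@H](C)[C@@H](O[Si](C)(C)C(C)(C)C)[C@@H](C)C[C@@H](C)C(=O)CC
F2 | step 16 | (3R,4R)-4-(benzyloxy)-3-methylpent-1-ene | C=C[C@@H](C)[C@@H](C)OCc1ccccc1
F3 | step 16 | (2S,3R)-3-(benzyloxy)-2-methylbutanal | O=C[C@@H](C)[C@@H](C)OCc1ccccc1
F4 | step 16 | 13-O-benzyl benzyl ester aldol adduct (C11 hydroxyl free, configured as in 28) | O=C(OCc1ccccc1)[C@H](C)[C@@H](O[Si](C)(C)C(C)(C)C)[C@H](C)[C@@H](O[Si](C)(C)C(C)(C)C)[C@@H](C)C[C@@H](C)C(=O)[C@H](C)[C@@H](O)[C@@H](C)[C@@H](C)OCc1ccccc1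
F5 | step 16 | 11-O-TBS ether of F4 | O=C(OCc1ccccc1)[C@H](C)[C@@H](O[Si](C)(C)C(C)(C)C)[C@H](C)[C@@H](O[Si](C)(C)C(C)(C)C)[C@@H](C)C[C@@H](C)C(=O)[C@H](C)[C@@H](O[Si](C)(C)C(C)(C)C)[C@@H](C)[C@@H](C)OCc1ccccc1
F6 | step 16 | 3,5,11-tris-O-TBS seco acid (13-hydroxy acid) | OC(=O)[C@H](C)[C@@H](O[Si](C)(C)C(C)(C)C)[C@H](C)[C@@H](O[Si](C)(C)C(C)(C)C)[C@@H](C)C[C@@H](C)C(=O)[C@H](C)[C@@H](O[Si](C)(C)C(C)(C)C)[C@@H](C)[C@@H](C)O
F7 | step 16 | 3,5,11-tris-O-TBS-8,8a-deoxyoleandolide | O=C1[C@H](C)[C@@H](O[Si](C)(C)C(C)(C)C)[C@H](C)[C@@H](O[Si](C)(C)C(C)(C)C)[C@@H](C)C[C@@H](C)C(=O)[C@H](C)[C@@H](O[Si](C)(C)C(C)(C)C)[C@@H](C)[C@@H](C)O1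
F8 | step 15 | (2R,3S)-3-methyl-4-oxobutan-2-yl ester of 18 (keto aldehyde) | O=C[C@@H](C)[C@@H](C)OC(=O)[C@H](C)[C@@H](O[Si](C)(C)C(C)(C)C)[C@H](C)[C@@H](O[Si](C)(C)C(C)(C)C)[C@@H](C)C[C@@H](C)C(=O)CC
F9 | step 15 | dimethyl acetal of F8 | COC(OC)[C@@H](C)[C@@H](C)OC(=O)[C@H](C)[C@@H](O[Si](C)(C)C(C)(C)C)[C@H](C)[C@@H](O[Si](C)(C)C(C)(C)C)[C@@H](C)C[C@@H](C)C(=O)CC
F10 | step 15 | C10-bromo derivative of F9 (epimers at C10) | COC(OC)[C@@H](C)[C@@H](C)OC(=O)[C@H](C)[C@@H](O[Si](C)(C)C(C)(C)C)[C@H](C)[C@@H](O[Si](C)(C)C(C)(C)C)[C@@H](C)C[C@@H](C)C(=O)C(Br)C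
F11 | step 14 | (Z)-dibutylboron enolate of 22 | C=C[C@@H](C)[C@@H](C)OC(=O)[C@H](C)[C@@H](O[Si](C)(C)C(C)(C)C)[C@H](C)[C@@H](O[Si](C)(C)C(C)(C)C)[C@@H](C)C[C@@H](C)/C(OB(CCCC)CCCC)=C/C
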